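With no rate constants in hand, I reckoned from the charges of this flask and its readings.

in all of them: X 12 mM (fed, over 25 s); D 12.6 mM

| charge | remark | time |
|---|---|---|
| maple | the very flask that is asked about, followed so far; the fed solution adds 0.50 times the starting volume |  |
| flask | the fed solution adds 0.50 times the starting volume | 2.0 h |

maple run (percent of the X charged)

| time / min | X / % | Q / % |
|---|---|---|
| 1.33 | 38.0 | 3.2 |
| 4.00 | 23.2 | 4.4 |
| 8.00 | 15.9 | 6.3 |
| 12.0 | 12.5 | 6.1 |
| 15.0 | 10.2 | 7.0 |
| 20.0 | 10.2 | 7.5 |

(scatter of a reading: 0.5 percentage points)

- amounts are per litre of the starting volume; all of the dose is in the solution fed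
- the reaction counts as stopped when no species that holds the X changes by six tenths of a point or more over the second half of the time

1. why nothing more happens at 2.0 h, or that something still does (all of X has reacted / forward and back rates have come level / it is still moving / D has run out first)
2. how much of the X has reacted by 2.0 h
3. how much Q there is at 2.0 h, in percent of the X charged
4. amount of Q if the flask were left three thousand times as long, in percent of the X charged

The zero of my scale was the equal charge, one D per X. If every X ended up holding one D, the part of D's own charge left over, which I call the spare share, would be one minus the ratio of the X charge to the D charge: 4.76 %. On that count of one D per X, X was the limiting reagent, by a narrow margin, and at one D per Q the ceiling for Q was 100 % of the X charged. My floor for Q was the last reading, 7.5 %. Carrying on unslowed the pace read between 8.00 min and 20.0 min gave 17.5 % at 2.0 h, a figure that carries the scatter of those readings. I therefore bracketed Q at 2.0 h between 7.5 % and 17.5 %, and Q in the long run between 7.5 % and 100 %.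

The forecast answered "D has run out first", with 93.5 % of X reacted, 10.5 % of Q at 2.0 h and 11 % in the long run, reasoning that “Each Q therefore costs a second D”. Both of its Q values stood inside my brackets.

The flask gave "it is still moving", with 91.7 % of X reacted, 14.2 % of Q at 2.0 h, below my upper mark, and 100 % in the long run, which is my ceiling.

    X ⇌ J (K = 1.30, k = 0.0330 s⁻¹)
    D + J ⇌ Z (K = 1000 M⁻¹, k = 0.170 M⁻¹ s⁻¹)
    X + D → Q (k = 0.0820 M⁻¹ s⁻¹)
    D + J ⇌ L (K = 2600 M⁻¹, k = 0.780 M⁻¹ s⁻¹)
    D + Z ⇌ G (K = 210 M⁻¹, k = 0.240 M⁻¹ s⁻¹)

At 2.00 h the flask still held 18 % of its D, more than the spare share of 4.76 %, while L held 47.5 % of the X charged. At that time X entered J 260 times as fast as it went to Q, forward rates alone, and over the run the backward turnover of that step came to 97 % of the forward one.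

In the neighbour charged with 32 mM of D, the spare share is 62.5 %. That neighbour kept 56 % of its D at 2.00 h, less than its spare share, and G, which holds a second D, stood at 20.9 % of the X charged.

The readings were generated by integration from invented constants; scatter was added.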